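**Retrosynthetic overview**
1. Target 22 ⇒ tris-MOM flavanone 21; the three acetals are removed last.
2. Ring C of 21 is opened at O1–C8a and C4–C4a in one step: aryne 19 (C4a≡C8a of ring A, released from silyl triflate 12) plus the silyl-masked (S)-β-oxy ester 17. C2 is set beforehand by asymmetric transfer hydrogenation and carried through untouched.
3. Enabling feature: the C5 oxygen of ring A is ortho to C4a, so it polarises the C4a≡C8a aryne (O1 adds at C8a, carbanion at C4a); O1 and C4 are 1,3-related across C2–C3, so acyl capture at C4a closes ring C as a six-membered ring.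
4. 12 ⇐ 2-methylresorcinol: bis-MOM ether, Ir C–H borylation/oxidation (sacrificial C8a oxygen), bromination at C4a, O-propargylation, semi-hydrogenation/aromatic Claisen (prenyl to C8), retro-Brook/triflation.
5. Ring order: rings A and B come from purchased arenes; ring C is formed last, in the key step.

Key step: step 11

Remark: the given SMILES is the (2S)-flavanone; the (S,S)-TsDPEN catalyst is assumed to give the (S)-carbinol from β-keto ester 15 as it does from aryl alkyl ketones (otherwise the (R,R)-catalyst would be used).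

**Step 1**
Reactants: 1 2-methylresorcinol
Product: 2 1,3-bis(methoxymethoxy)-2-methylbenzene
Conditions: NaH, MOMCl, DMF, 0 °C → rt
Reagents that add atoms: chloromethyl methyl ether, COCCl
Why: Williamson-type O-alkylation of both phenoxides (MOM protection); no stereocentre is involved.

**Step 2**
Reactants: 2 1,3-bis(methoxymethoxy)-2-methylbenzene
Product: 4 3,5-bis(methoxymethoxy)-4-methylphenol, via pinacol boronate 3 (not isolated)
Conditions: [Ir(OMe)(cod)]2 (cat.), dtbpy (cat.), B2pin2, THF, 80 °C; then aq. NaOH, H2O2, 0 °C → rt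
Reagents that add atoms: bis(pinacolato)diboron, CC1(C)OB(OC1(C)C)B1OC(C)(C)C(C)(C)O1 (boron of 3 only); hydrogen peroxide, OO (phenol oxygen of 4)
Why: Sterically controlled Ir-catalysed C–H borylation should occur only at C5, the one C–H with no ortho substituent, and oxidation of the C–B bond gives the phenol at the same carbon (borylation/oxidation).

**Step 3**
Reactants: 4 3,5-bis(methoxymethoxy)-4-methylphenol
Product: 5 2-bromo-3,5-bis(methoxymethoxy)-4-methylphenol
Conditions: NBS (1.0 equiv), CH2Cl2, −78 °C
Reagents that add atoms: N-bromosuccinimide, O=C1CCC(=O)N1Br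
Why: Electrophilic aromatic bromination of the phloroglucinol-type phenol at one of its two equivalent ortho positions (para is blocked by methyl); one equivalent at low temperature limits dibromination.

**Step 4**
Reactants: 5 2-bromo-3,5-bis(methoxymethoxy)-4-methylphenol; 6 3-chloro-3-methylbut-1-yne
Product: 7 1-bromo-2,4-bis(methoxymethoxy)-3-methyl-6-[(2-methylbut-3-yn-2-yl)oxy]benzene
Conditions: DBU, CuCl2 (cat.), MeCN, 0 °C
Reagents that add atoms: none
Why: Copper-catalysed O-alkylation of the phenoxide by the tertiary propargylic chloride, the standard entry to aryl 1,1-dimethylpropargyl ethers.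

**Step 5**
Reactants: 7 1-bromo-2,4-bis(methoxymethoxy)-3-methyl-6-[(2-methylbut-3-yn-2-yl)oxy]benzene
Product: 9 2-bromo-3,5-bis(methoxymethoxy)-4-methyl-6-(3-methylbut-2-en-1-yl)phenol, via dimethylallyl ether 8 (not isolated)
Conditions: H2 (1 atm), Lindlar catalyst, quinoline, toluene, rt; filter; then 110 °C
Reagents that add atoms: none
Why: Lindlar semi-hydrogenation should stop at the 1,1-dimethylallyl ether, which undergoes aromatic Claisen [3,3] rearrangement to the only free ortho carbon (the other carries Br), delivering the terminal CH2 to the ring and hence the normal prenyl group.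

**Step 6**
Reactants: 9 2-bromo-3,5-bis(methoxymethoxy)-4-methyl-6-(3-methylbut-2-en-1-yl)phenol
Product: 12 3,5-bis(methoxymethoxy)-4-methyl-2-(3-methylbut-2-en-1-yl)-6-(trimethylsilyl)phenyl trifluoromethanesulfonate, via aryl trimethylsilyl ether 10 (not isolated), via lithium silylphenoxide 11 (not isolated)
Conditions: HMDS, 70 °C, evaporate; n-BuLi, THF, −78 → −40 °C; Tf2O, −78 °C
Reagents that add atoms: hexamethyldisilazane, C[Si](C)(C)N[Si](C)(C)C; triflic anhydride, O=S(=O)(OS(=O)(=O)C(F)(F)F)C(F)(F)F
Why: O-silylation, Br–Li exchange and 1,3 O→C silyl shift (retro-Brook rearrangement) place SiMe3 on the carbon that carried Br, and the lithium phenoxide is then triflated; this is the standard o-silylaryl triflate synthesis.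

**Step 7**
Reactants: 13 4'-hydroxyacetophenone
Product: 14 1-[4-(methoxymethoxy)phenyl]ethan-1-one
Conditions: NaH, MOMCl, DMF, 0 °C → rt
Reagents that add atoms: chloromethyl methyl ether, COCCl
Why: O-alkylation of the phenoxide (MOM protection); the phenol is far more acidic than the ketone α-position.

**Step 8**
Reactants: 14 1-[4-(methoxymethoxy)phenyl]ethan-1-one
Product: 15 methyl 3-[4-(methoxymethoxy)phenyl]-3-oxopropanoate
Conditions: NaH, (MeO)2CO, THF, reflux; HCl quench at 0 °C
Reagents that add atoms: dimethyl carbonate, COC(=O)OC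
Why: Crossed Claisen condensation of the ketone enolate with dimethyl carbonate, driven by deprotonation of the β-keto ester formed.

**Step 9**
Reactants: 15 methyl 3-[4-(methoxymethoxy)phenyl]-3-oxopropanoate
Product: 16 methyl (3S)-3-hydroxy-3-[4-(methoxymethoxy)phenyl]propanoate
Conditions: RuCl[(S,S)-TsDPEN](p-cymene) (cat.), HCO2H/Et3N (5:2), DMF, 30 °C
Reagents that add atoms: none
Why: Noyori–Ikariya asymmetric transfer hydrogenation; the CH/π contact between the aryl group and the η6-arene of the catalyst fixes the face of hydride delivery and should set the carbinol carbon (future C2) as S.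

**Step 10**
Reactants: 16 methyl (3S)-3-hydroxy-3-[4-(methoxymethoxy)phenyl]propanoate
Product: 17 methyl (3S)-3-[4-(methoxymethoxy)phenyl]-3-[(trimethylsilyl)oxy]propanoate
Conditions: TMSCl, Et3N, CH2Cl2, 0 °C; filter through a pad with pentane
Reagents that add atoms: chlorotrimethylsilane, C[Si](C)(C)Cl
Why: O-silylation of the secondary alcohol; the C–O bond at the stereocentre is not touched, so the configuration is kept.

**Step 11**
Reactants: 12 3,5-bis(methoxymethoxy)-4-methyl-2-(3-methylbut-2-en-1-yl)-6-(trimethylsilyl)phenyl trifluoromethanesulfonate; 17 methyl (3S)-3-[4-(methoxymethoxy)phenyl]-3-[(trimethylsilyl)oxy]propanoate (1.3 equiv)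
Product: 21 (2S)-5,7-bis(methoxymethoxy)-2-[4-(methoxymethoxy)phenyl]-6-methyl-8-(3-methylbut-2-en-1-yl)-2,3-dihydro-4H-chromen-4-one, via potassium alkoxide 18 (not isolated), via aryne 19 (not isolated), via aryl anion 20 (not isolated)
Conditions: KF, 18-crown-6, THF, −20 → 0 °C; pH 7 buffer quench
Reagents that add atoms: none
Why: Proposed new method: fluoride strips SiMe3 from 12 (loss of triflate gives aryne 19, C4a≡C8a) and from 17 (giving alkoxide 18 with no O–H in the flask); 18 adds through oxygen to C8a and the carbanion left at C4a (20) attacks the ester carbonyl and expels methoxide, so O1–C8a and C4–C4a form in one operation. The closest known reaction type is the aryne annulation of salicylate esters to xanthones (phenoxide addition to the aryne, then anionic acyl cyclisation), together with O-arylation of aliphatic alkoxides by arynes; new here is an aliphatic, enolisable β-oxy ester as the four-atom partner. Ring C closes by a 6-exo-trig acyl substitution at C4 after the intermolecular O-arylation (formal [4+2] across the aryne). No stereocentre is created: no bond at C2 is made or broken, so the S configuration of 17 should be carried into 21. The step needs O-attack at C8a rather than C4a and acylation rather than protonation of the C4a carbanion: the first is secured by the C5 OMOM group, whose inductive pull distorts the aryne so that the nucleophile attacks the distal carbon and the charge develops next to oxygen, the second by silyl masking of the hydroxyl (no proton donor) and the six-membered transition state. Low temperature and consumption of the released methoxide by the C–SiMe3 group of 12 (which it also converts to aryne) should limit base-induced ring opening of 21.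

**Step 12**
Reactants: 21 (2S)-5,7-bis(methoxymethoxy)-2-[4-(methoxymethoxy)phenyl]-6-methyl-8-(3-methylbut-2-en-1-yl)-2,3-dihydro-4H-chromen-4-one
Product: 22 (2S)-5,7-dihydroxy-2-(4-hydroxyphenyl)-6-methyl-8-(3-methylbut-2-en-1-yl)-2,3-dihydro-4H-chromen-4-one (6-methyl-8-prenylnaringenin)
Conditions: 3 M HCl (aq.), MeOH, 40 °C
Reagents that add atoms: none
Why: Acid-catalysed methanolysis of the three MOM acetals (transacetalisation to dimethoxymethane); C2 is not involved, and the mild temperature should spare the prenyl alkene and the pyranone ring.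

**Compound list**
1 | 2-methylresorcinol (2-methylbenzene-1,3-diol) | Cc1c(O)cccc1O | starting material
2 | 1,3-bis(methoxymethoxy)-2-methylbenzene | Cc1c(OCOC)cccc1OCOC | intermediate
3 | 2-[3,5-bis(methoxymethoxy)-4-methylphenyl]-4,4,5,5-tetramethyl-1,3,2-dioxaborolane | Cc1c(OCOC)cc(B2OC(C)(C)C(C)(C)O2)cc1OCOC | intermediate
4 | 3,5-bis(methoxymethoxy)-4-methylphenol | Cc1c(OCOC)cc(O)cc1OCOC | intermediate
5 | 2-bromo-3,5-bis(methoxymethoxy)-4-methylphenol | Cc1c(OCOC)c(Br)c(O)cc1OCOC | intermediate
6 | 3-chloro-3-methylbut-1-yne | C#CC(C)(C)Cl | starting material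
7 | 1-bromo-2,4-bis(methoxymethoxy)-3-methyl-6-[(2-methylbut-3-yn-2-yl)oxy]benzene | C#CC(C)(C)Oc1cc(OCOC)c(C)c(OCOC)c1Br | intermediate
8 | 1-bromo-2,4-bis(methoxymethoxy)-3-methyl-6-[(2-methylbut-3-en-2-yl)oxy]benzene | C=CC(C)(C)Oc1cc(OCOC)c(C)c(OCOC)c1Br | intermediate
9 | 2-bromo-3,5-bis(methoxymethoxy)-4-methyl-6-(3-methylbut-2-en-1-yl)phenol | CC(C)=CCc1c(O)c(Br)c(OCOC)c(C)c1OCOC | intermediate
10 | [2-bromo-3,5-bis(methoxymethoxy)-4-methyl-6-(3-methylbut-2-en-1-yl)phenoxy]trimethylsilane | CC(C)=CCc1c(O[Si](C)(C)C)c(Br)c(OCOC)c(C)c1OCOC | intermediate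
11 | lithium 3,5-bis(methoxymethoxy)-4-methyl-2-(3-methylbut-2-en-1-yl)-6-(trimethylsilyl)phenolate | [Li+].[O-]c1c(CC=C(C)C)c(OCOC)c(C)c(OCOC)c1[Si](C)(C)C | intermediate
12 | 3,5-bis(methoxymethoxy)-4-methyl-2-(3-methylbut-2-en-1-yl)-6-(trimethylsilyl)phenyl trifluoromethanesulfonate | CC(C)=CCc1c(OS(=O)(=O)C(F)(F)F)c([Si](C)(C)C)c(OCOC)c(C)c1OCOC | intermediate
13 | 4'-hydroxyacetophenone | CC(=O)c1ccc(O)cc1 | starting material
14 | 1-[4-(methoxymethoxy)phenyl]ethan-1-one | CC(=O)c1ccc(OCOC)cc1 | intermediate
15 | methyl 3-[4-(methoxymethoxy)phenyl]-3-oxopropanoate | COC(=O)CC(=O)c1ccc(OCOC)cc1 | intermediate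
16 | methyl (3S)-3-hydroxy-3-[4-(methoxymethoxy)phenyl]propanoate | O[C@H](c1ccc(OCOC)cc1)CC(=O)OC | intermediate
17 | methyl (3S)-3-[4-(methoxymethoxy)phenyl]-3-[(trimethylsilyl)oxy]propanoate | C[Si](C)(C)O[C@H](c1ccc(OCOC)cc1)CC(=O)OC | intermediate
18 | potassium (1S)-3-methoxy-1-[4-(methoxymethoxy)phenyl]-3-oxopropan-1-olate | [K+].[O-][C@H](c1ccc(OCOC)cc1)CC(=O)OC | intermediate
19 | 3,5-bis(methoxymethoxy)-4-methyl-6-(3-methylbut-2-en-1-yl)benzyne (triple bond between the former C–SiMe3 and C–OTf carbons) | CC(C)=CCC1=C(OCOC)C(C)=C(OCOC)C#C1 | intermediate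
20 | potassium 2-{(1S)-3-methoxy-1-[4-(methoxymethoxy)phenyl]-3-oxopropoxy}-4,6-bis(methoxymethoxy)-5-methyl-3-(3-methylbut-2-en-1-yl)benzen-1-ide | CC(C)=CCc1c(OCOC)c(C)c(OCOC)[c-]c1O[C@H](c1ccc(OCOC)cc1)CC(=O)OC.[K+] | intermediate
21 | (2S)-5,7-bis(methoxymethoxy)-2-[4-(methoxymethoxy)phenyl]-6-methyl-8-(3-methylbut-2-en-1-yl)-2,3-dihydro-4H-chromen-4-one | CC(C)=CCc1c(OCOC)c(C)c(OCOC)c2c1O[C@H](c1ccc(OCOC)cc1)CC2=O | intermediate
22 | (2S)-5,7-dihydroxy-2-(4-hydroxyphenyl)-6-methyl-8-(3-methylbut-2-en-1-yl)-2,3-dihydro-4H-chromen-4-one (6-methyl-8-prenylnaringenin) | CC(C)=CCc1c(O)c(C)c(O)c2c1O[C@H](c1ccc(O)cc1)CC2=O | target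

**Step count**
Total: 12 steps. Longest linear sequence: 8 steps (steps 1–6, 11, 12).

**Steps most likely to fail**

Step 11 (proposed new method). The C4a carbanion may be quenched by proton transfer from the ester α-CH2 before it acylates, which would lead to β-elimination of the aryloxide. The alkoxide may undergo retro-aldol cleavage or transesterification before it meets the aryne. Fluoride or methoxide may open the pyranone ring of the product by retro-oxa-Michael reaction and erode the C2 configuration. The fallback uses only known reaction types, sets out from 12 and returns at 21. Aryne generation from 12 with CsF in THF at 125 °C in the presence of acetic acid (intermolecular C–O insertion of a carboxylic acid into the aryne, same regiochemistry) should give 1-[2-hydroxy-4,6-bis(methoxymethoxy)-5-methyl-3-(3-methylbut-2-en-1-yl)phenyl]ethan-1-one F1. Condensation with DMF dimethyl acetal in toluene at 90 °C should give (E)-3-(dimethylamino)-1-[2-hydroxy-4,6-bis(methoxymethoxy)-5-methyl-3-(3-methylbut-2-en-1-yl)phenyl]prop-2-en-1-one F2. Cyclisation on silica gel or in warm acetic acid, with loss of dimethylamine, should give 5,7-bis(methoxymethoxy)-6-methyl-8-(3-methylbut-2-en-1-yl)-4H-chromen-4-one F3. Rh(I)/chiral diene-catalysed asymmetric conjugate addition (Hayashi–Miyaura type) of commercial [4-(methoxymethoxy)phenyl]boronic acid, with the ligand enantiomer that delivers the aryl group to the face giving 2S, then leads to 21. The stereocentre is set by the catalyst in this variant, after ring C already exists.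

Step 5. The semi-hydrogenation may run on to the saturated ether or remove the aryl bromine, and the tertiary allyl ether may lose isoprene on heating instead of rearranging. The fallback sets out from 5 (bypassing 7) and returns at 9. Methyl 2-methylbut-3-en-2-yl carbonate F4 would be prepared from 2-methylbut-3-en-2-ol (n-BuLi, ClCO2Me, THF). Tsuji–Trost O-allylation of 5 with it (Pd(PPh3)4, THF, 0 °C) should give ether 8 directly, with no hydrogen in the flask. The Claisen rearrangement to 9 would then be run under Eu(fod)3 catalysis in CHCl3 at 50 °C instead of thermally.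

Step 12. Under protic acid the prenyl alkene may cyclise onto the liberated C7 hydroxyl (chroman formation) or add HCl/MeOH, and the pyranone ring may open and reclose with loss of configuration at C2. The fallback sets out from 21 and returns at 22. Treatment with TMSOTf/2,2'-bipyridyl in CH2Cl2 at 0 °C exchanges the aryl MOM acetals for silyl ethers without free protic acid and should give (2S)-6-methyl-8-(3-methylbut-2-en-1-yl)-5,7-bis[(trimethylsilyl)oxy]-2-{4-[(trimethylsilyl)oxy]phenyl}-2,3-dihydro-4H-chromen-4-one F5. Hydrolysis of F5 with water at neutral pH then releases 22.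

**Further compounds**
F1 | step 11 | 1-[2-hydroxy-4,6-bis(methoxymethoxy)-5-methyl-3-(3-methylbut-2-en-1-yl)phenyl]ethan-1-one | CC(=O)c1c(O)c(CC=C(C)C)c(OCOC)c(C)c1OCOC
F2 | step 11 | (E)-3-(dimethylamino)-1-[2-hydroxy-4,6-bis(methoxymethoxy)-5-methyl-3-(3-methylbut-2-en-1-yl)phenyl]prop-2-en-1-one | CN(C)/C=C/C(=O)c1c(O)c(CC=C(C)C)c(OCOC)c(C)c1OCOC
F3 | step 11 | 5,7-bis(methoxymethoxy)-6-methyl-8-(3-methylbut-2-en-1-yl)-4H-chromen-4-one | O=c1ccoc2c1c(OCOC)c(C)c(OCOC)c2CC=C(C)C
F4 | step 5 | methyl 2-methylbut-3-en-2-yl carbonate | COC(=O)OC(C)(C)C=C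
F5 | step 12 | (2S)-6-methyl-8-(3-methylbut-2-en-1-yl)-5,7-bis[(trimethylsilyl)oxy]-2-{4-[(trimethylsilyl)oxy]phenyl}-2,3-dihydro-4H-chromen-4-one | CC(C)=CCc1c(O[Si](C)(C)C)c(C)c(O[Si](C)(C)C)c2c1O[C@H](c1ccc(O[Si](C)(C)C)cc1)CC2=O
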